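Remark on the chemistry: ethoxyacetylene is taken as its commercial solution in hexanes, and the racemic centres of the four-membered-ring intermediates are left uncontrolled because aromatization removes them.

## Analysis of the target

Target 21 is 2,4-dihydroxy-5-methyl-6-(13-methyltetradecyl)benzoic acid. It has one benzene ring with CO2H at C1, OH at C2, OH at C4, CH3 at C5 and the iso-branched C15 chain at C6; only C3 carries hydrogen. There is no stereocentre, since the chain ends in an isopropyl group, so the only control problem is regiochemistry. The sensitive unit is the 2,4-dihydroxybenzoic acid with an ortho alkyl group: such acids lose CO2 on heating or in acid by ipso protonation of the electron-rich ring, and the free resorcinol oxidizes easily, so the acid should be made last and isolated cold. The difficulty is the contiguous substitution: methyl and chain sit on neighbouring carbons (C5, C6), the carboxyl lies on the far side of the chain, and stepwise substitution of a plain 5-alkylresorcinol would not distinguish its open positions cleanly. The strategy rests on the arc C2(O)–C3(H)–C4(O)–C5(CH3)–C6(alkyl): two meta oxygens with hydrogen between them, followed by two carbon substituents. A vinylketene (supplying C4 as its carbonyl carbon, with C1, C6 and C5) and a terminal alkoxyalkyne (supplying C3 and C2) assemble exactly this arc in one operation. The remaining open position C1, ortho to the C2 oxygen, then takes the carboxyl.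

## Retrosynthetic reasoning

**21 to 19.** The C1–CO2H bond is cut first, because the acid is the most fragile group and should not be carried through other steps. This gives diol 19, a robust arene. The forward reaction must put the carboxyl at C1 (ortho to C2–OH, para to C4–OH, beside the chain) and not at C3 between the two hydroxyls. A magnesium-templated ortho-carboxylation, which ends in chelate 20, is the reaction type that takes this course with 5-alkylresorcinols.

**19 to 17.** One O–ethyl bond is cut, leading to monoether 17, the compound that the ring-forming step delivers. The ether cannot be kept through the carboxylation: in 17 the only free hydroxyl is at C4, flanked by the methyl-bearing C5 and by C3, so an ortho-carboxylation would go to C3. Only after the C2 oxygen is freed is C1 ortho to a phenol.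

**17 to 11 and 12.** Three ring bonds are cut at once, C3–C4, C1–C2 and C4–C5, giving cyclobutenone 11 and ynol ether 12. The cut divides the ring into a two-carbon piece (C2 with its oxygen, C3 with its hydrogen) and a four-carbon piece that already holds the C4 oxygen as a carbonyl group, the methyl, the chain and the unsubstituted C1. The adjacent methyl and chain, the hardest feature to install on a preformed arene, are fixed by the C3–C4 bond of 11 before any ring exists. In the forward direction 11 opens to vinylketene 13, which adds 12 across its ketene C=C bond to give 14; this opens to 15 and closes to 16, which tautomerizes to the phenol. The one selectivity that matters is the orientation of 12, and its polarization dictates it.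

**11 to 7 and 8.** The C1–C2 and C3–C4 bonds of the cyclobutenone are cut, a (2+2) retron leading to terminal alkyne 7 and keteniminium ion 9 made from amide 8. This puts the chain on an alkyne, where it is easy to build, and draws the carbonyl carbon, C4 and its methyl from a three-carbon amide. The forward cycloaddition must place the chain at C3: the terminal alkyne carbon attacks the central carbon of 9, positive charge develops at the substituted carbon, and that carbon closes onto the CH(CH3) carbon. Hydrolysis of iminium salt 10 gives 11.

**7 to 1 and 2.** Alkyne 7 is cut between the triple bond and its propargylic carbon, giving bromide 6 and a two-carbon alkynyl nucleophile. Bromide 6 comes from alcohol 4 by a functional-group change. Alcohol 4 is cut at C12–C13 into bromo alcohol 1 and Grignard reagent 2, which supplies the isopropyl end; a copper-catalysed coupling that tolerates the alkoxide 3 makes this bond without protecting the hydroxyl.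

## Alternatives that were turned down

**Alternative 1:** The ring is traced to pyrone A1 (methyl 4-methoxy-6-(13-methyltetradecyl)-2-oxo-2H-pyran-5-carboxylate) and ketene acetal A2 (1,1-dimethoxyprop-1-ene) by cutting C5–C6 and C3–C4.
- Key step: an inverse-electron-demand Diels–Alder reaction joins the nucleophilic CH(CH3) carbon of A2 to pyrone C6 and the acetal carbon to pyrone C3. Decarboxylative loss of the lactone bridge and elimination of one methoxy group give methyl 2,4-dimethoxy-5-methyl-6-(13-methyltetradecyl)benzoate A3.
- For: the carboxyl carbon is present from the start and the polarity of the partners fixes all five substituents. On this point it is stronger than the chosen route, which still has to win a C1-versus-C3 contest in its last step.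
- Against: the 4-methoxy group makes A1 a vinylogous carbonate and so a less electron-poor diene. The new bond at C6 forms at a fully substituted carbon bearing the long chain. A1 is itself a multi-step target. A3 carries three methyl groups (two aryl ethers and a doubly ortho-substituted ester), and removing them needs Lewis acid and forcing hydrolysis on a ring that decarboxylates easily.
- Comparison: the chosen route has one ether, removes it before the acid exists, and releases the acid by cold acidification; it is not longer.

**Alternative 2:** Cutting C1–C2 and C5–C6 leads to diene A4 (1-methoxy-1,3-bis(trimethylsilyloxy)penta-1,3-diene) and alkynoate A5 (benzyl 16-methylheptadec-2-ynoate), the latter one acylation step from alkyne 7.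
- Key step: a thermal Diels–Alder reaction joins the methyl-bearing terminus of A4 to the chain-bearing carbon of A5 and the ketene acetal carbon to the ester-bearing carbon. Loss of the methoxy and silyl groups gives benzyl 2,4-dihydroxy-5-methyl-6-(13-methyltetradecyl)benzoate A6, and hydrogenolysis would free 21.
- For: it is the shortest on paper (six steps in the longest line), the carboxyl comes with the dienophile, and the last step is neutral and cold. On step count and mildness of the endgame it beats the chosen route.
- Against: an alkynoate with one ester and a β-alkyl group is a weak dienophile. The methyl on the diene terminus hinders the reactive conformer and the approach, and the C5–C6 bond joins two substituted carbons. At the temperatures such a pair would need, silyl ketene acetal dienes undergo silyl migration and decomposition.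
- Comparison: the chosen route pairs a ketene carbonyl carbon with an ynol ether, a polarity-matched and far more reactive couple that reacts at or below about 110 °C. It pays for this with one more step and a late carboxylation.

**Alternative 3:** The C1–C6 bond is cut in a polyketide-like sense, leading to diketo-dioxinone A7 (6-(3,17-dimethyl-2,4-dioxooctadecyl)-2,2-dimethyl-4H-1,3-dioxin-4-one).
- Key step: an intramolecular aldol reaction of dioxinone C5 on the chain-side ketone under a mild amine base, then dehydration and enolization, would give benzodioxinone A8 (7-hydroxy-2,2,6-trimethyl-5-(13-methyltetradecyl)-4H-1,3-benzodioxin-4-one). Hydrolysis of the cyclic acetal-ester would give 21.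
- For: the ring closes at ambient temperature and the carboxyl is present in masked form, so no regiochemical question arises at C1. On these points it is at least as strong as the chosen route.
- Against: A7 is a 1,3,5-tricarbonyl compound with a methyl on the carbon between two ketones. It needs either a C-selective methylation of a 1,3-diketone or strong-base acylation with a long-chain acyl donor, over several enolate steps. Such compounds exist as tautomer mixtures, can cyclize through oxygen to pyranones, and can undergo retro-Claisen cleavage. Opening A8 to the free acid needs hot aqueous base followed by acidification of a decarboxylation-prone acid.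
- Comparison: the chosen route fixes the methyl position by a C–C bond in cyclobutenone 11 rather than by alkylation selectivity, its intermediates before the arene are stable, and it is of comparable or shorter length.

Key step: step 5

## Route

Step 1
Reactants: 1 12-bromododecan-1-ol; 2 isopropylmagnesium chloride
Product: 4 13-methyltetradecan-1-ol, via chloromagnesium 12-bromododecan-1-olate 3 (not isolated)
Conditions: 2 (2.5 equiv), Li2CuCl4 (3 mol %), THF, −10 → 0 °C; then 1 M HCl
Reagents that add atoms: none
Why: The first equivalent of 2 deprotonates the alcohol and the second couples at the primary C–Br bond under Li2CuCl4 catalysis (Kochi-type copper-catalysed Grignard–alkyl halide cross-coupling), which tolerates a magnesium alkoxide and a secondary Grignard reagent.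

Step 2
Reactants: 4 13-methyltetradecan-1-ol
Product: 6 1-bromo-13-methyltetradecane, via alkoxyphosphonium bromide 5 (not isolated)
Conditions: CBr4, PPh3, CH2Cl2, 0 °C → rt
Reagents that add atoms: carbon tetrabromide, BrC(Br)(Br)Br; triphenylphosphine, c1ccc(cc1)P(c1ccccc1)c1ccccc1 (phosphorus part only in intermediate 5)
Why: Appel bromination; bromide displaces triphenylphosphine oxide from the alkoxyphosphonium ion by SN2 at an unhindered primary carbon, and no stereocentre is involved.

Step 3
Reactants: 6 1-bromo-13-methyltetradecane
Product: 7 15-methylhexadec-1-yne
Conditions: LiC≡CH·H2NCH2CH2NH2 (1.5 equiv), DMSO, 10 °C → rt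
Reagents that add atoms: lithium acetylide–ethylenediamine complex, [Li]C#C.NCCN
Why: SN2 alkylation of an acetylide by an unbranched primary bromide in DMSO; elimination should be minor for this substrate.

Step 4
Reactants: 7 15-methylhexadec-1-yne; 8 N,N-dimethylpropionamide
Product: 11 rac-4-methyl-3-(13-methyltetradecyl)cyclobut-2-en-1-one, via keteniminium triflate 9 (not isolated), via cyclobuteniminium triflate 10 (not isolated)
Conditions: 8 (1.3 equiv), Tf2O (1.4 equiv), ClCH2CH2Cl, −20 °C; then 7 and 2,4,6-collidine (1.4 equiv, slow addition), → 80 °C; then H2O, aq. NaHCO3, rt
Reagents that add atoms: water, O; triflic anhydride, O=S(=O)(OS(=O)(=O)C(F)(F)F)C(F)(F)F (only the triflate counter-ion of intermediates 9 and 10)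
Why: Ghosez keteniminium–alkyne (2+2) cycloaddition: O-triflylation of 8 and loss of the α-proton give 9, the terminal carbon of 7 attacks its central carbon so that charge develops at the substituted alkyne carbon, which closes onto the CH(CH3) carbon and puts the chain at C3; hydrolysis of 10 gives the enone. The C4 centre forms racemic and is destroyed in step 5.

Step 5
Reactants: 11 rac-4-methyl-3-(13-methyltetradecyl)cyclobut-2-en-1-one; 12 ethoxyacetylene
Product: 17 5-ethoxy-2-methyl-3-(13-methyltetradecyl)phenol, via vinylketene 13 (not isolated), via 4-alkenyl-3-ethoxycyclobutenone 14 (not isolated), via dienylketene 15 (not isolated), via cyclohexa-2,4-dienone 16 (not isolated)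
Conditions: 12 (2.5 equiv, hexane solution), toluene, sealed tube, 80 °C, then 110 °C; then 5% KOH, MeOH, rt
Reagents that add atoms: none
Why: This is a Danheiser benzannulation, a thermal cascade of four pericyclic steps between a cyclobutenone and an alkoxyalkyne. At 80 °C 11 undergoes conrotatory 4π opening of its C1–C4 bond, the methyl rotating outward, to give (E)-vinylketene 13. The ketene C=C bond of 13 adds (2+2) across the triple bond of 12, the hydrogen-bearing alkyne carbon bonding to the ketene carbonyl carbon (target C3–C4) and the oxygen-bearing carbon to the ketene α-carbon (target C1–C2), which gives 14. Cyclobutenone 14 opens by a second 4π step to dienylketene 15, and the benzene ring, the only ring closed, forms by thermal disrotatory 6π electrocyclization between the ketene carbon and the CH(CH3) terminus (target C4–C5); dienone 16 then tautomerizes to phenol 17. No stereocentre remains, because the racemic centres of 11, 14 and 16 are all erased on aromatization. The selectivity needed is the orientation of the ketene–ynol ether cycloaddition; the nucleophilic β-carbon of 12 and the electrophilic ketene carbonyl carbon secure it and place hydrogen, not the ethoxy group, between the two oxygens. Ring opening of 14 that turns the alkenyl group away from the ketene is reversible, so material should funnel through the cyclizable isomer 15. The KOH treatment cleaves any aryl ester formed when 17 traps 13.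

Step 6
Reactants: 17 5-ethoxy-2-methyl-3-(13-methyltetradecyl)phenol
Product: 19 4-methyl-5-(13-methyltetradecyl)benzene-1,3-diol, via bis(dibromoboryl) ether 18 (not isolated)
Conditions: BBr3 (3 equiv), CH2Cl2, −78 °C → rt; then H2O, 0 °C
Reagents that add atoms: boron tribromide, BrB(Br)Br (boron and bromine only in intermediate 18; 19 gains no heavy atom)
Why: Lewis-acid dealkylation of an aryl ethyl ether: BBr3 binds the ether oxygen and bromide attacks the ethyl CH2 by SN2, while the aryl C–O bonds and the saturated chain are untouched; water hydrolyses the aryl borates to the diol.

Step 7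
Reactants: 19 4-methyl-5-(13-methyltetradecyl)benzene-1,3-diol
Product: 21 2,4-dihydroxy-5-methyl-6-(13-methyltetradecyl)benzoic acid, via magnesium chelate 20 (not isolated)
Conditions: MeOMgOCO2Me (2 M in DMF, 10 equiv), 120 °C, N2 sweep; then cold 1 M HCl, 0 °C, extraction and drying without heating
Reagents that add atoms: methyl magnesium carbonate (methoxymagnesium methyl carbonate), COC(=O)O[Mg]OC
Why: Stiles-type ortho-carboxylation with methyl magnesium carbonate: the magnesium phenoxide delivers CO2 to an ortho carbon and the six-membered chelate 20 holds the product against reversal. Attack at C1, which is also para to the C4 hydroxyl, is the course 5-alkylresorcinols take to 6-alkyl-2,4-dihydroxybenzoic acids; cold acidification frees the acid.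

## Compound list

1 | 12-bromododecan-1-ol | OCCCCCCCCCCCCBr | starting material
2 | isopropylmagnesium chloride | CC(C)[Mg]Cl | starting material
3 | chloromagnesium 12-bromododecan-1-olate | BrCCCCCCCCCCCCO[Mg]Cl | intermediate
4 | 13-methyltetradecan-1-ol | CC(C)CCCCCCCCCCCCO | intermediate
5 | (13-methyltetradecyloxy)triphenylphosphonium bromide | CC(C)CCCCCCCCCCCCO[P+](c1ccccc1)(c1ccccc1)c1ccccc1.[Br-] | intermediate
6 | 1-bromo-13-methyltetradecane | CC(C)CCCCCCCCCCCCBr | intermediate
7 | 15-methylhexadec-1-yne | CC(C)CCCCCCCCCCCCC#C | intermediate
8 | N,N-dimethylpropionamide | CCC(=O)N(C)C | starting material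
9 | N,N-dimethylprop-1-en-1-ylideneammonium triflate (keteniminium triflate) | CC=C=[N+](C)C.[O-]S(=O)(=O)C(F)(F)F | intermediate
10 | rac-N,N-dimethyl-4-methyl-3-(13-methyltetradecyl)cyclobut-2-en-1-iminium triflate | CC1C(=[N+](C)C)C=C1CCCCCCCCCCCCC(C)C.[O-]S(=O)(=O)C(F)(F)F | intermediate
11 | rac-4-methyl-3-(13-methyltetradecyl)cyclobut-2-en-1-one | CC1C(=O)C=C1CCCCCCCCCCCCC(C)C | intermediate
12 | ethoxyacetylene | CCOC#C | starting material
13 | (3E)-3-(13-methyltetradecyl)penta-1,3-dien-1-one (vinylketene) | O=C=C/C(CCCCCCCCCCCCC(C)C)=C/C | intermediate
14 | rac-3-ethoxy-4-[(2E)-16-methylheptadec-2-en-3-yl]cyclobut-2-en-1-one | CCOC1=CC(=O)C1/C(CCCCCCCCCCCCC(C)C)=C/C | intermediate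
15 | (3E,5E)-3-ethoxy-5-(13-methyltetradecyl)hepta-1,3,5-trien-1-one (dienylketene) | CCO/C(C=C=O)=C/C(CCCCCCCCCCCCC(C)C)=C/C | intermediate
16 | rac-3-ethoxy-6-methyl-5-(13-methyltetradecyl)cyclohexa-2,4-dien-1-one | CCOC1=CC(=O)C(C)C(CCCCCCCCCCCCC(C)C)=C1 | intermediate
17 | 5-ethoxy-2-methyl-3-(13-methyltetradecyl)phenol | CCOc1cc(O)c(C)c(CCCCCCCCCCCCC(C)C)c1 | intermediate
18 | 5-methyl-4-(13-methyltetradecyl)-1,3-phenylene bis(dibromoborinate) (bis(dibromoboryl) ether of 19) | BrB(Br)Oc1cc(OB(Br)Br)c(C)c(CCCCCCCCCCCCC(C)C)c1 | intermediate
19 | 4-methyl-5-(13-methyltetradecyl)benzene-1,3-diol | Cc1c(O)cc(O)cc1CCCCCCCCCCCCC(C)C | intermediate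
20 | magnesium chelate of 4-hydroxy-5-methyl-6-(13-methyltetradecyl)-2-oxidobenzoate (Mg bridging the phenoxide and carboxylate oxygens) | Cc1c(O)cc2O[Mg]OC(=O)c2c1CCCCCCCCCCCCC(C)C | intermediate
21 | 2,4-dihydroxy-5-methyl-6-(13-methyltetradecyl)benzoic acid | Cc1c(O)cc(O)c(C(=O)O)c1CCCCCCCCCCCCC(C)C | target

## Step count and risk

Total step count: 7. Longest linear sequence: 7 steps (1 to 21); 2, 8 and 12 enter as purchased reagents.

**Step 5 (key step).** The most likely failure is thermal loss of the ynol ether, by evaporation and by retro-ene fragmentation above about 100 °C, before it has trapped the vinylketene. The ketene would then be consumed by dimerization or by acylating the phenol product. A second possibility is incomplete electrocyclic opening of the intermediate cyclobutenone at the lower temperature.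

Fallback, from bromide 6 back to 17: generate the same vinylketene at room temperature by photochemical Wolff rearrangement (the second-generation variant of the benzannulation). The sodium salt of dimethyl (2-oxopropyl)phosphonate (NaH, DMF, NaI cat., 60 °C) is alkylated with 6 to give dimethyl (16-methyl-2-oxoheptadecan-3-yl)phosphonate F1. Horner–Wadsworth–Emmons reaction of F1 with acetaldehyde (NaH, THF) gives (3E)-3-(13-methyltetradecyl)pent-3-en-2-one F2. Kinetic enolization of the methyl group (LiN(SiMe3)2, THF, −78 °C) and trifluoroacetylation with CF3CO2CH2CF3 give (5E)-1,1,1-trifluoro-5-(13-methyltetradecyl)hept-5-ene-2,4-dione F3. Detrifluoroacetylative diazo transfer (MsN3, Et3N, MeCN) gives (3E)-1-diazo-3-(13-methyltetradecyl)pent-3-en-2-one F4. Irradiation of F4 with 12 in ClCH2CH2Cl at room temperature, then brief warming to 80 °C after excess 12 has been removed, should give 17 through 13, 14, 15 and 16.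

**Step 4.** The aldo-keteniminium ion can condense with itself or with the base faster than it adds to a weakly nucleophilic monoalkylacetylene. The ring double bond may also migrate toward the methyl-bearing carbon during hydrolysis. That migration is tolerable: the isomeric enone would give the other monoethyl ether in step 5, and step 6 converges it on the same diol 19.

Fallback, from bromide 6 back to 11 (it also bypasses step 3): methylketene F5, generated in the flask from propionyl chloride and Et3N, is trapped by 12 in a ketene–ynol ether (2+2) cycloaddition to give rac-3-ethoxy-4-methylcyclobut-2-en-1-one F6. The Grignard reagent 13-methyltetradecylmagnesium bromide F7, made from 6 (Mg, THF), adds 1,2 to F6 at −78 °C to give 3-ethoxy-4-methyl-1-(13-methyltetradecyl)cyclobut-2-en-1-ol F8 (mixture of diastereomers). Dilute HCl then hydrolyses the enol ether with allylic transposition and loss of the alcohol function, giving 11.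

**Step 7.** Carboxylation may occur at C3 between the two hydroxyls instead of at C1, which is buttressed by the chain and the neighbouring methyl. Conversion may be incomplete because the carboxylation is reversible. The product may lose CO2 during acidic work-up or drying.

Fallback, from diol 19 back to 21: Vilsmeier–Haack formylation (POCl3, DMF, 0 °C → rt; aq. NaOAc), which with 5-alkylresorcinols goes para to one hydroxyl and ortho to the other, gives 2,4-dihydroxy-5-methyl-6-(13-methyltetradecyl)benzaldehyde F9. Lindgren–Pinnick oxidation (NaClO2, NaH2PO4, H2NSO3H as hypochlorite scavenger, aqueous dioxane, 0 °C) then gives 21 without any hot step.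

**Step 1.** The secondary Grignard reagent may reduce or eliminate the bromide by β-hydride transfer, or homocouple, and coupling may be slow if the magnesium alkoxide aggregates.

Fallback, from bromo alcohol 1 back to 4: heating 1 with PPh3 in MeCN gives (12-hydroxydodecyl)triphenylphosphonium bromide F10. The ylide formed with two equivalents of NaN(SiMe3)2 in THF reacts with acetone (Wittig reaction) to give 13-methyltetradec-12-en-1-ol F11. Hydrogenation (H2, Pd/C, EtOAc) gives 4.

## Further compounds

F1 | step 5 | dimethyl (16-methyl-2-oxoheptadecan-3-yl)phosphonate (racemic) | COP(=O)(OC)C(CCCCCCCCCCCCC(C)C)C(C)=O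
F2 | step 5 | (3E)-3-(13-methyltetradecyl)pent-3-en-2-one | C/C=C(\CCCCCCCCCCCCC(C)C)C(C)=O
F3 | step 5 | (5E)-1,1,1-trifluoro-5-(13-methyltetradecyl)hept-5-ene-2,4-dione | C/C=C(\CCCCCCCCCCCCC(C)C)C(=O)CC(=O)C(F)(F)F
F4 | step 5 | (3E)-1-diazo-3-(13-methyltetradecyl)pent-3-en-2-one | C/C=C(\CCCCCCCCCCCCC(C)C)C(=O)C=[N+]=[N-]
F5 | step 4 | methylketene (prop-1-en-1-one) | CC=C=O
F6 | step 4 | rac-3-ethoxy-4-methylcyclobut-2-en-1-one | CCOC1=CC(=O)C1C
F7 | step 4 | 13-methyltetradecylmagnesium bromide | CC(C)CCCCCCCCCCCC[Mg]Br
F8 | step 4 | 3-ethoxy-4-methyl-1-(13-methyltetradecyl)cyclobut-2-en-1-ol (racemic, mixture of diastereomers) | CCOC1=CC(O)(CCCCCCCCCCCCC(C)C)C1C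
F9 | step 7 | 2,4-dihydroxy-5-methyl-6-(13-methyltetradecyl)benzaldehyde | Cc1c(O)cc(O)c(C=O)c1CCCCCCCCCCCCC(C)C
F10 | step 1 | (12-hydroxydodecyl)triphenylphosphonium bromide | OCCCCCCCCCCCC[P+](c1ccccc1)(c1ccccc1)c1ccccc1.[Br-]
F11 | step 1 | 13-methyltetradec-12-en-1-ol | CC(C)=CCCCCCCCCCCCO
A1 | alternative 1 | methyl 4-methoxy-6-(13-methyltetradecyl)-2-oxo-2H-pyran-5-carboxylate | COC(=O)C1=C(CCCCCCCCCCCCC(C)C)OC(=O)C=C1OC
A2 | alternative 1 | 1,1-dimethoxyprop-1-ene | CC=C(OC)OC
A3 | alternative 1 | methyl 2,4-dimethoxy-5-methyl-6-(13-methyltetradecyl)benzoate | COC(=O)c1c(OC)cc(OC)c(C)c1CCCCCCCCCCCCC(C)C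
A4 | alternative 2 | 1-methoxy-1,3-bis(trimethylsilyloxy)penta-1,3-diene | COC(O[Si](C)(C)C)=CC(O[Si](C)(C)C)=CC
A5 | alternative 2 | benzyl 16-methylheptadec-2-ynoate | CC(C)CCCCCCCCCCCCC#CC(=O)OCc1ccccc1
A6 | alternative 2 | benzyl 2,4-dihydroxy-5-methyl-6-(13-methyltetradecyl)benzoate | O=C(OCc1ccccc1)c1c(O)cc(O)c(C)c1CCCCCCCCCCCCC(C)C
A7 | alternative 3 | 6-(3,17-dimethyl-2,4-dioxooctadecyl)-2,2-dimethyl-4H-1,3-dioxin-4-one (racemic) | CC(C)CCCCCCCCCCCCC(=O)C(C)C(=O)CC1=CC(=O)OC(C)(C)O1
A8 | alternative 3 | 7-hydroxy-2,2,6-trimethyl-5-(13-methyltetradecyl)-4H-1,3-benzodioxin-4-one | Cc1c(O)cc2OC(C)(C)OC(=O)c2c1CCCCCCCCCCCCC(C)C
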